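**Assumption:** the target is the enantiomer drawn, i.e. the (−)-β-pinene series, which matches commercial (1R)-(−)-nopol. The pinane is numbered as in pinene (C1/C5 bridgeheads, C6 = CMe2) and chroman atoms carry primes. Nothing here has been run; the route is a proposal.

## Retrosynthetic overview

1. Euglobal G3 (10) ⇒ spirochroman 8 by removing the 8'-CHO (late formylation of the only free ring position).
2. 8 ⇒ triol 7 by cutting the O1'–C2 (spiro) bond: Markovnikov O–H addition of the 4-OH (para to the acyl group) across the pinene C2=C3 bond. This closes the pyran ring and sets the spiro centre.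
3. 7 ⇒ acylphloroglucinol 3 + aldehyde 5 (ArC–CH2 bond, reductive alkylation).
4. 3 ⇒ phloroglucinol 1 + isovaleryl chloride 2; 5 ⇒ (−)-nopol 4 (chiral pool, carries C1 and C5).
5. Ring order: the arene and the pinane bicycle are bought; the dihydropyran ring is the only ring formed (step 4).

## Route

Step 1
Reactants: 1 phloroglucinol; 2 isovaleryl chloride
Product: 3 1-(2,4,6-trihydroxyphenyl)-3-methylbutan-1-one
Conditions: AlCl3 (3.5 equiv), PhNO2, 0 → 65 °C; then ice/2 M HCl
Reagents that add atoms: none
Why: Friedel–Crafts acylation of the very electron-rich symmetric triol at carbon, with aluminium chelation of the resulting 2-hydroxyaryl ketone deactivating the ring against a second acylation; no stereocentre.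

Step 2
Reactants: 4 (−)-nopol
Product: 5 2-[(1R,5S)-6,6-dimethylbicyclo[3.1.1]hept-2-en-2-yl]acetaldehyde
Conditions: Dess–Martin periodinane (1.2 equiv), NaHCO3 (3 equiv), CH2Cl2, 0 °C → rt; used at once
Reagents that add atoms: none
Why: Dess–Martin oxidation stops at the aldehyde under buffered near-neutral conditions, so the β,γ-alkene does not move into conjugation and the C1/C5 bridgehead centres are untouched.

Step 3
Reactants: 3 1-(2,4,6-trihydroxyphenyl)-3-methylbutan-1-one (2 equiv, excess recovered); 5 2-[(1R,5S)-6,6-dimethylbicyclo[3.1.1]hept-2-en-2-yl]acetaldehyde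
Product: 7 1-{3-[2-((1R,5S)-6,6-dimethylbicyclo[3.1.1]hept-2-en-2-yl)ethyl]-2,4,6-trihydroxyphenyl}-3-methylbutan-1-one, via o-quinone methide 6 (not isolated)
Conditions: L-proline (20 mol%), Hantzsch ester (1.2 equiv), EtOH, 25 °C
Reagents that add atoms: none
Why: Three-component reductive alkylation (Knoevenagel-type condensation then hydride transfer): a ring C–H of 3 attacks the proline iminium of 5, loss of proline gives o-quinone methide 6, and the Hantzsch ester reduces it by 1,4-hydride delivery before a second phenol can trap it; the two free ring positions of 3 are equivalent, excess 3 limits dialkylation, and no stereocentre is formed.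

Step 4
Reactants: 7 1-{3-[2-((1R,5S)-6,6-dimethylbicyclo[3.1.1]hept-2-en-2-yl)ethyl]-2,4,6-trihydroxyphenyl}-3-methylbutan-1-one
Product: 8 1-[(1R,2R,5S)-5',7'-dihydroxy-6,6-dimethyl-3',4'-dihydrospiro[bicyclo[3.1.1]heptane-2,2'-chromen]-6'-yl]-3-methylbutan-1-one
Conditions: IDPi acid HN[P(=NSO2CF3)(O2Binol*)]2 (5 mol%; Binol* = (S)-3,3'-bis[3,5-bis(trifluoromethyl)phenyl]-1,1'-binaphthalene-2,2'-diolate), CHCl3 (0.02 M), 4 Å MS, −20 → 0 °C; filter through basic alumina at full conversion
Reagents that add atoms: none
Why: Proposed new method: a confined, strongly acidic imidodiphosphorimidate protonates C3 of the trisubstituted pinene alkene while its P=N–Tf anion hydrogen-bonds and deprotonates the most acidic, unchelated 4-OH, so that C2–O bond formation is concerted-asynchronous inside a tight ion pair and outruns cyclobutane opening or Wagner–Meerwein shift of the pinan-2-yl cation; the 6-exo attack is strongly favoured on the alkene face anti to the gem-dimethyl bridge (oxygen anti, CH2 syn to that bridge, 2R; substrate control, so the catalyst antipode is not critical), and the ketone-chelated, buttressed 2-OH stays out, giving the 6'-acyl chroman; the closest known reaction types are the confined-acid intramolecular hydroalkoxylation of unactivated 1,1-disubstituted alkenes by aliphatic alcohols and the acid-mediated cyclisation of o-prenylphenols to 2,2-dimethylchromans, neither shown for a phenol adding to a rearrangement-prone pinene alkene.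

Step 5
Reactants: 8 1-[(1R,2R,5S)-5',7'-dihydroxy-6,6-dimethyl-3',4'-dihydrospiro[bicyclo[3.1.1]heptane-2,2'-chromen]-6'-yl]-3-methylbutan-1-one
Product: 10 euglobal G3, via aryl iminium salt 9 (not isolated)
Conditions: POCl3 (1.5 equiv), DMF (3 equiv), EtOAc, 0 °C → rt; then H2O, rt
Reagents that add atoms: N,N-dimethylformamide, CN(C)C=O (formyl carbon); water, O (formyl oxygen)
Why: Vilsmeier–Haack formylation, in which the chloroiminium electrophile substitutes the only remaining ring C–H (two ortho oxygens, one para oxygen) and water hydrolyses iminium 9 to the aldehyde; holding the temperature at or below 25 °C avoids attack at the ketone α-CH2 (chromone formation) and ionisation of the spiro ether, so no stereocentre is affected.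

## Compound list

1 | phloroglucinol (benzene-1,3,5-triol) | Oc1cc(O)cc(O)c1 | starting material
2 | isovaleryl chloride (3-methylbutanoyl chloride) | CC(C)CC(Cl)=O | starting material
3 | 1-(2,4,6-trihydroxyphenyl)-3-methylbutan-1-one | CC(C)CC(=O)c1c(O)cc(O)cc1O | intermediate
4 | (−)-nopol, 2-[(1R,5S)-6,6-dimethylbicyclo[3.1.1]hept-2-en-2-yl]ethan-1-ol | OCCC1=CC[C@H]2C[C@@H]1C2(C)C | starting material
5 | 2-[(1R,5S)-6,6-dimethylbicyclo[3.1.1]hept-2-en-2-yl]acetaldehyde | O=CCC1=CC[C@H]2C[C@@H]1C2(C)C | intermediate
6 | 6-[2-((1R,5S)-6,6-dimethylbicyclo[3.1.1]hept-2-en-2-yl)ethylidene]-3,5-dihydroxy-2-(3-methylbutanoyl)cyclohexa-2,4-dien-1-one (o-quinone methide, alkene geometry not defined) | CC(C)CC(=O)C1=C(O)C=C(O)C(=CCC2=CC[C@H]3C[C@@H]2C3(C)C)C1=O | intermediate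
7 | 1-{3-[2-((1R,5S)-6,6-dimethylbicyclo[3.1.1]hept-2-en-2-yl)ethyl]-2,4,6-trihydroxyphenyl}-3-methylbutan-1-one | CC(C)CC(=O)c1c(O)cc(O)c(CCC2=CC[C@H]3C[C@@H]2C3(C)C)c1O | intermediate
8 | 1-[(1R,2R,5S)-5',7'-dihydroxy-6,6-dimethyl-3',4'-dihydrospiro[bicyclo[3.1.1]heptane-2,2'-chromen]-6'-yl]-3-methylbutan-1-one (ring oxygen anti to the gem-dimethyl bridge) | CC(C)CC(=O)c1c(O)cc2c(c1O)CC[C@@]1(CC[C@H]3C[C@@H]1C3(C)C)O2 | intermediate
9 | N-{[(1R,2R,5S)-5',7'-dihydroxy-6,6-dimethyl-6'-(3-methylbutanoyl)-3',4'-dihydrospiro[bicyclo[3.1.1]heptane-2,2'-chromen]-8'-yl]methylidene}-N-methylmethanaminium dichlorophosphate | CC(C)CC(=O)c1c(O)c(C=[N+](C)C)c2c(c1O)CC[C@@]1(CC[C@H]3C[C@@H]1C3(C)C)O2.[O-]P(=O)(Cl)Cl | intermediate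
10 | euglobal G3, (1R,2R,5S)-5',7'-dihydroxy-6,6-dimethyl-6'-(3-methylbutanoyl)-3',4'-dihydrospiro[bicyclo[3.1.1]heptane-2,2'-chromene]-8'-carbaldehyde | CC(C)CC(=O)c1c(O)c(C=O)c2c(c1O)CC[C@@]1(CC[C@H]3C[C@@H]1C3(C)C)O2 | target

## Step count and risks

Total steps: 5. Longest linear sequence: 4 (1 → 3 → 7 → 8 → 10, or 4 → 5 → 7 → 8 → 10).

**Step 4 (proposed new ring closure) is the most likely to fail.** The pinan-2-yl cation can open to p-menthene-type or bornyl-type products if C–O bond formation is not fast enough. The 2-OH may compete and give the 8'-acyl regioisomer. The tertiary aryl ether can re-ionise if the acid is left in contact with product. The fallback is known chemistry, sets out from 3 and comes back at 8. Heat 3 with paraformaldehyde and excess (−)-β-pinene (C=C1CC[C@H]2C[C@@H]1C2(C)C) in AcOH with NaOAc at 80 °C. Knoevenagel condensation gives the 3-methylene o-quinone methide F1 (not isolated). It undergoes the biomimetic inverse-demand hetero-Diels–Alder reaction with the exocyclic alkene on the face anti to the gem-dimethyl bridge. This gives 8 together with its 8'-acyl regioisomer, which is removed by chromatography. Steps 2 and 3 are then not needed.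

**Step 3 (reductive alkylation) is the second risk.** Aldehyde 5 can self-condense or slip into conjugation under amine catalysis, and the o-quinone methide 6 can be trapped by a second molecule of 3 or lead to dialkylation. The fallback sets out from 3 and comes back at 8. Add CH2=CHMgBr to commercial (1R,5S)-(+)-nopinone (O=C1CC[C@H]2C[C@@H]1C2(C)C) in THF at −78 °C. Attack anti to the gem-dimethyl bridge gives (1R,2S,5S)-2-ethenyl-6,6-dimethylbicyclo[3.1.1]heptan-2-ol F2. Couple F2 with 3 (2 equiv) by dehydrative Tsuji–Trost C-allylation with the zerovalent palladium catalyst Pd(PPh3)4 and BEt3 in THF at 50 °C. The ring carbon attacks the unhindered terminus of the π-allyl, giving the exocyclic-alkene isomer 1-{3-[2-((1R,5S)-6,6-dimethylbicyclo[3.1.1]heptan-2-ylidene)ethyl]-2,4,6-trihydroxyphenyl}-3-methylbutan-1-one F3 (E/Z mixture). F3 is then closed under the step 4 conditions in the 6-endo mode through the same C2 ion pair, giving 8.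

**Step 5 (formylation) is the third risk.** The HCl formed may ionise the spiro ether of 8, and the Vilsmeier reagent may attack the 2-hydroxyaryl ketone side chain. The fallback sets out from 8 and comes back at 10. Treat 8 with MgCl2, Et3N and paraformaldehyde in MeCN at reflux (magnesium-phenoxide-directed ortho-formylation under basic conditions). The magnesium 7'-phenoxide delivers formaldehyde to C8', giving the 8'-hydroxymethyl intermediate F4 (not isolated). F4 is oxidised in the flask by hydride transfer to a second formaldehyde to give 10, with no strong acid present.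

## Further compounds

F1 | step 4 | 3,5-dihydroxy-6-methylidene-2-(3-methylbutanoyl)cyclohexa-2,4-dien-1-one (o-quinone methide) | CC(C)CC(=O)C1=C(O)C=C(O)C(=C)C1=O
F2 | step 3 | (1R,2S,5S)-2-ethenyl-6,6-dimethylbicyclo[3.1.1]heptan-2-ol | C=C[C@@]1(O)CC[C@H]2C[C@@H]1C2(C)C
F3 | step 3 | 1-{3-[2-((1R,5S)-6,6-dimethylbicyclo[3.1.1]heptan-2-ylidene)ethyl]-2,4,6-trihydroxyphenyl}-3-methylbutan-1-one | CC(C)CC(=O)c1c(O)cc(O)c(CC=C2CC[C@H]3C[C@@H]2C3(C)C)c1O
F4 | step 5 | 1-[(1R,2R,5S)-5',7'-dihydroxy-8'-(hydroxymethyl)-6,6-dimethyl-3',4'-dihydrospiro[bicyclo[3.1.1]heptane-2,2'-chromen]-6'-yl]-3-methylbutan-1-one | CC(C)CC(=O)c1c(O)c(CO)c2c(c1O)CC[C@@]1(CC[C@H]3C[C@@H]1C3(C)C)O2
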